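At early times the west run and the east run lose Qa at nearly one pace, though east holds twice the Qc. The reciprocal of the fraction of Qa left, the usual second-order plot, shows it.

all flasks: Qa 0.50 M
- west: Qb 1.1 equiv; Qc 0.57 equiv; run made earlier
- east: Qb 1.1 equiv; Qc 1.2 equiv; run made earlier
- dawn: Qb 1.10 equiv; Qc 0.500 equiv; time 3.0 h
- dusk: Qb 1.10 equiv; Qc 0.750 equiv; time 3.0 h

| run | time / min | Qa / % | Qe / % |
|---|---|---|---|
| west | 8.00 | 85.8 | 11.4 |
| west | 25.0 | 70.0 | 18.9 |
| west | 40.0 | 61.2 | 19.3 |
| west | 60.0 | 53.5 | 17.7 |
| west | 90.0 | 45.9 | 15.2 |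
| west | 120 | 41.0 | 13.0 |
| east | 10.0 | 84.2 | 13.6 |
| east | 15.0 | 77.8 | 15.2 |
| east | 30.0 | 66.7 | 19.3 |
| east | 50.0 | 57.2 | 18.6 |
| east | 80.0 | 47.4 | 15.4 |
| east | 120 | 38.4 | 13.1 |

(standard deviation of a reading: 0.5 percentage points)

- part of the Qa that has reacted at the end, dawn
- part of the Qa that has reacted at the end, dusk
- what raising the equivalents of Qc from its lowest to its highest value here does to the part of the Qa that has reacted (changes below 5 percentage points count as none) (it rises / it falls / no change)

Carry one number, the mean slope, the rise of that reciprocal from its starting value divided by the time: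

mean slope = (1/fraction left − 1) / time

By their early readings it is 0.0171 min⁻¹ in west and 0.0166 min⁻¹ in east. By the last readings it is 0.0120 min⁻¹ and 0.0134 min⁻¹.

Replacing the curve by this mean has a cost. The mean line puts west at 58.1% Qa left at 60.0 min, but the reading is 53.5%. West's slope over its last interval is 0.00868 min⁻¹, lower than the mean.

So I reckon two simple versions of the flask. In the first, the mean slope simply continues. Drawn on a straight line in equivalents of Qc, it is 0.0118 min⁻¹ for dawn and 0.0124 min⁻¹ for dusk:

reacted = 1 − 1/(1 + slope × time)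

dawn 68.1%, dusk 69.0%

In the second, west climbs on from its last reading at the late slope and reaches 66.2%. The slope has been falling, so I take the first as too high; but the late slope rests on one interval between two scattered readings of west, so I don't take the second as a bound. I commit to the middle of the two for dawn, near 67.1%, with dusk higher by the gap of the first version, 0.90 percentage points, which counts as no change.

The forecast differs: 61.5% for dawn, 67% for dusk, and the verdict it rises, reading west's falling slope as “suggesting base depletion once much has been used”.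

The flask gives 66.9% for dawn and 67.6% for dusk, so no change, a difference of 0.75 points.

    Qh ⇌ Qd, rate k1*(cs1 - [Qd]) while solid is left; crystals form when [Qd] > cs1 (solubility = 0.160 M, k = 3.90 min⁻¹)
    Qa + Qe → Qk (k = 0.0442 L mol⁻¹ min⁻¹)
    Qd + Qc ⇌ Qg (K = 433 L mol⁻¹, k = 0.525 L mol⁻¹ min⁻¹)
    Qa + Qb → Qd + Qe (k = 0.0408 L mol⁻¹ min⁻¹)
    Qb + Qd ⇌ Qf, settled at all times (K = 2100 L mol⁻¹)
    2 Qb → Qj (k = 0.0359 L mol⁻¹ min⁻¹)

Dusk's own mean slope over 3.0 h is 0.0116 min⁻¹, lower than west's 0.0120 min⁻¹ over 120 min. Taken on to a reading of dusk at 5.0 h, it gives 77.7% reacted, and that neighbouring flask shows 76.9%.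

All runs are simulated with constants of no real substance, noise included.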